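**Retrosynthetic overview**

1. Core numbering used throughout: dibenzo[a,d][7]annulene, C5 = benzyl-bearing methine, C10 = aryl-bearing methine, C11 = CH2. Phenols are carried as methyl ethers and freed last (BBr3).
2. C10–H is installed last by ionic hydrogenation of a C10=C11 stilbene inside the rigid pentacycle (cis to C5–H). Before that, the six-membered ring is closed by a zerovalent-nickel ArBr/ArOTf biaryl coupling.
3. C5: a 3,5-dimethoxybenzyl (ring A) Grignard reagent adds to the C5 ketone. The C5–H centre is set by chiral phosphoric acid/Hantzsch ester reduction of the ortho-quinone methide, which uses the C4 phenol (later the triflate).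
4. Seven-membered ring: Friedel–Crafts acylation of a 2-(2,2-diarylethyl)benzoic acid, then DDQ to the C10=C11 alkene. The acid comes from Friedel–Crafts alkylation of veratrole by a 3-arylisochromanone.
5. Key C10–C11 bond: aldol addition of the lithium dienolate of methyl 2,4-dimethoxy-6-methylbenzoate (ring C) to veratraldehyde. Ring order: lactone (temporary) → seven-membered carbocycle → six-membered ring.

Assumption: 1 is bought (otherwise MeI/K2CO3 on methyl orsellinate), and (R)-TRIP is taken to give the 5R centre; the antipodal acid is used if the first run shows the opposite sense.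

**Route**

Step 1
Reactants: 1 methyl 2,4-dimethoxy-6-methylbenzoate; 2 3,4-dimethoxybenzaldehyde
Product: 5 rac-3-(3,4-dimethoxyphenyl)-6,8-dimethoxyisochroman-1-one, via lithium dienolate 3 (not isolated), via lithium aldolate 4 (not isolated)
Conditions: LiN(iPr)2 (1.1 equiv), THF, −78 °C; then 2, −78 °C → rt; aq HCl
Reagents that add atoms: none
Why: Lateral deprotonation of the ortho-toluate gives a dienolate whose aldol addition to the aldehyde forms the C10–C11 bond and is made irreversible by lactonisation of the aldolate onto the neighbouring ester; the new stereocentre is racemic and is erased in steps 2 and 4.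

Step 2
Reactants: 5 rac-3-(3,4-dimethoxyphenyl)-6,8-dimethoxyisochroman-1-one; 6 1,2-dimethoxybenzene (veratrole)
Product: 7 2-[2,2-bis(3,4-dimethoxyphenyl)ethyl]-4,6-dimethoxybenzoic acid
Conditions: CF3CO2H–CH2Cl2 (1:1), 6 (10 equiv), 0 °C → rt
Reagents that add atoms: none
Why: Friedel–Crafts alkylation, in which acid ionises the 3,4-dimethoxybenzylic lactone C–O bond and veratrole captures the cation para to a methoxy group, giving an acid with two identical aryl groups on C10 (no stereocentre).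

Step 3
Reactants: 7 2-[2,2-bis(3,4-dimethoxyphenyl)ethyl]-4,6-dimethoxybenzoic acid
Product: 8 rac-10-(3,4-dimethoxyphenyl)-2,4,7,8-tetramethoxy-10,11-dihydro-5H-dibenzo[a,d][7]annulen-5-one
Conditions: P2O5–MeSO3H (Eaton's reagent), 25–40 °C
Reagents that add atoms: none
Why: Intramolecular Friedel–Crafts acylation (the classical dibenzosuberone ring closure) at the position para to OMe of either equivalent veratryl ring closes the seven-membered ring; C10 becomes a racemic stereocentre that is removed in step 4.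

Step 4
Reactants: 8 rac-10-(3,4-dimethoxyphenyl)-2,4,7,8-tetramethoxy-10,11-dihydro-5H-dibenzo[a,d][7]annulen-5-one
Product: 9 10-(3,4-dimethoxyphenyl)-2,4,7,8-tetramethoxy-5H-dibenzo[a,d][7]annulen-5-one
Conditions: DDQ (1.5 equiv), 1,4-dioxane, 80 °C
Reagents that add atoms: none
Why: Benzylic dehydrogenation, in which DDQ abstracts the doubly benzylic, methoxy-activated C10–H as hydride and loss of a C11 proton gives the conjugated triaryl alkene, removing the racemic centre.

Step 5
Reactants: 9 10-(3,4-dimethoxyphenyl)-2,4,7,8-tetramethoxy-5H-dibenzo[a,d][7]annulen-5-one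
Product: 10 10-(3,4-dimethoxyphenyl)-4-hydroxy-2,7,8-trimethoxy-5H-dibenzo[a,d][7]annulen-5-one
Conditions: BCl3 (1.5 equiv), CH2Cl2, −78 → 0 °C; H2O
Reagents that add atoms: none
Why: Chelation-controlled ether cleavage, in which BCl3 bound to the C5 ketone removes only the peri C4 methyl ether and leaves the other five.

Step 6
Reactants: 11 3,5-dimethoxybenzyl alcohol
Product: 12 2-bromo-3,5-dimethoxybenzyl alcohol
Conditions: NBS (1.0 equiv), MeCN, 0 °C
Reagents that add atoms: N-bromosuccinimide, O=C1CCC(=O)N1Br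
Why: Electrophilic aromatic bromination of the resorcinol-type ring goes ortho to the CH2OH group (para to one OMe) and not between the two methoxy groups.

Step 7
Reactants: 12 2-bromo-3,5-dimethoxybenzyl alcohol
Product: 13 2-bromo-3,5-dimethoxybenzyl chloride
Conditions: SOCl2, cat. DMF, CH2Cl2, 0 °C → rt
Reagents that add atoms: thionyl chloride, O=S(Cl)Cl
Why: Chlorodehydroxylation of the benzylic alcohol through its chlorosulfite.

Step 8
Reactants: 13 2-bromo-3,5-dimethoxybenzyl chloride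
Product: 14 (2-bromo-3,5-dimethoxybenzyl)magnesium chloride (used as solution)
Conditions: Mg turnings (3 equiv), Et2O, 0 °C, slow addition
Reagents that add atoms: magnesium, [Mg]
Why: Grignard formation, in which magnesium inserts into the benzylic C–Cl bond much faster than into the hindered, electron-rich aryl C–Br bond, while slow addition at 0 °C limits Wurtz coupling.

Step 9
Reactants: 10 10-(3,4-dimethoxyphenyl)-4-hydroxy-2,7,8-trimethoxy-5H-dibenzo[a,d][7]annulen-5-one; 14 (2-bromo-3,5-dimethoxybenzyl)magnesium chloride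
Product: 15 rac-5-(2-bromo-3,5-dimethoxybenzyl)-10-(3,4-dimethoxyphenyl)-2,7,8-trimethoxy-5H-dibenzo[a,d][7]annulene-4,5-diol
Conditions: 14 (3.5 equiv), THF–Et2O, 0 °C → rt; aq NH4Cl
Reagents that add atoms: none
Why: Grignard 1,2-addition to the diaryl ketone after the first equivalent has deprotonated the phenol; the carbinol centre is racemic and is ionised in step 10.

Step 10
Reactants: 15 rac-5-(2-bromo-3,5-dimethoxybenzyl)-10-(3,4-dimethoxyphenyl)-2,7,8-trimethoxy-5H-dibenzo[a,d][7]annulene-4,5-diol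
Product: 16 (5R)-5-(2-bromo-3,5-dimethoxybenzyl)-10-(3,4-dimethoxyphenyl)-2,7,8-trimethoxy-5H-dibenzo[a,d][7]annulen-4-ol
Conditions: (R)-TRIP [(R)-3,3′-bis(2,4,6-triisopropylphenyl)-1,1′-binaphthyl-2,2′-diyl hydrogen phosphate, 10 mol %], Hantzsch ester (1.5 equiv), 5 Å MS, toluene, 25–40 °C
Reagents that add atoms: none
Why: Chiral Brønsted acid-catalysed transfer hydrogenation, in which the acid dehydrates the o-hydroxybenzylic tertiary alcohol to an ortho-quinone methide of fixed geometry and, hydrogen-bonded to its oxygen and to the Hantzsch ester N–H, directs hydride to one face of C5 to set the 5R centre.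

Step 11
Reactants: 16 (5R)-5-(2-bromo-3,5-dimethoxybenzyl)-10-(3,4-dimethoxyphenyl)-2,7,8-trimethoxy-5H-dibenzo[a,d][7]annulen-4-ol
Product: 17 (5R)-5-(2-bromo-3,5-dimethoxybenzyl)-10-(3,4-dimethoxyphenyl)-2,7,8-trimethoxy-5H-dibenzo[a,d][7]annulen-4-yl trifluoromethanesulfonate
Conditions: (CF3SO2)2O, pyridine, CH2Cl2, 0 °C
Reagents that add atoms: trifluoromethanesulfonic anhydride, O=S(=O)(OS(=O)(=O)C(F)(F)F)C(F)(F)F
Why: O-sulfonylation of the phenol gives the aryl triflate that serves as the second electrophile for biaryl closure, without touching C5.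

Step 12
Reactants: 17 (5R)-5-(2-bromo-3,5-dimethoxybenzyl)-10-(3,4-dimethoxyphenyl)-2,7,8-trimethoxy-5H-dibenzo[a,d][7]annulen-4-yl trifluoromethanesulfonate
Product: 18 (5R)-pentacyclic stilbene: 17 with Br and OTf replaced by a bond between C2 of the benzyl ring and C4 of the core (new 9,10-dihydrophenanthrene ring, C10=C11 kept, seven OMe)
Conditions: Ni(cod)2 (2.5 equiv), 2,2′-bipyridine (2.5 equiv), DMF, 60 °C
Reagents that add atoms: none
Why: Intramolecular Ullmann-type (Semmelhack) coupling, in which zerovalent nickel inserts into the aryl C–Br and C–OTf bonds and reductive elimination forms the biaryl bond at the two pre-marked carbons, so the regiochemistry is fixed and C5 is untouched.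

Step 13
Reactants: 18 (5R)-pentacyclic stilbene
Product: 19 (5R,10S)-hepta-O-methyl ether of the target (C5–H and C10–H cis)
Conditions: Et3SiH (6 equiv), CF3CO2H–CH2Cl2 (1:4), −20 → 0 °C
Reagents that add atoms: none
Why: Ionic hydrogenation, in which protonation at C11 gives the bis(methoxyaryl)-stabilised C10 cation coplanar with ring B, one face of which is covered by ring C, so Et3SiH delivers hydride to the open face that also carries C5–H and sets 10S (H/H cis).

Step 14
Reactants: 19 (5R,10S)-hepta-O-methyl ether of the target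
Product: 20 target CNP0306974.1, (5R,10S) in core numbering
Conditions: BBr3 (14 equiv), CH2Cl2, −78 °C → rt; H2O
Reagents that add atoms: none
Why: Lewis acid cleavage of all seven aryl methyl ethers; the two benzylic C–H stereocentres carry no leaving group and are not touched.

**Compound list**

1 | methyl 2,4-dimethoxy-6-methylbenzoate | COC(=O)c1c(C)cc(OC)cc1OC | starting material
2 | 3,4-dimethoxybenzaldehyde (veratraldehyde) | COc1ccc(C=O)cc1OC | starting material
3 | lithium dienolate of 1 (lithium 1-methoxy-1-(2,4-dimethoxy-6-methylidenecyclohexa-2,4-dien-1-ylidene)methanolate) | COC(O[Li])=C1C(OC)=CC(OC)=CC1=C | intermediate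
4 | lithium 1-(3,4-dimethoxyphenyl)-2-[3,5-dimethoxy-2-(methoxycarbonyl)phenyl]ethan-1-olate (racemic) | COC(=O)c1c(CC(O[Li])c2ccc(OC)c(OC)c2)cc(OC)cc1OC | intermediate
5 | rac-3-(3,4-dimethoxyphenyl)-6,8-dimethoxyisochroman-1-one | COc1cc2c(c(OC)c1)C(=O)OC(c1ccc(OC)c(OC)c1)C2 | intermediate
6 | 1,2-dimethoxybenzene (veratrole) | COc1ccccc1OC | starting material
7 | 2-[2,2-bis(3,4-dimethoxyphenyl)ethyl]-4,6-dimethoxybenzoic acid | COc1cc(CC(c2ccc(OC)c(OC)c2)c2ccc(OC)c(OC)c2)c(C(=O)O)c(OC)c1 | intermediate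
8 | rac-10-(3,4-dimethoxyphenyl)-2,4,7,8-tetramethoxy-10,11-dihydro-5H-dibenzo[a,d][7]annulen-5-one | COc1cc2c(c(OC)c1)C(=O)c1cc(OC)c(OC)cc1C(c1ccc(OC)c(OC)c1)C2 | intermediate
9 | 10-(3,4-dimethoxyphenyl)-2,4,7,8-tetramethoxy-5H-dibenzo[a,d][7]annulen-5-one | COc1cc2c(c(OC)c1)C(=O)c1cc(OC)c(OC)cc1C(c1ccc(OC)c(OC)c1)=C2 | intermediate
10 | 10-(3,4-dimethoxyphenyl)-4-hydroxy-2,7,8-trimethoxy-5H-dibenzo[a,d][7]annulen-5-one | COc1cc2c(c(O)c1)C(=O)c1cc(OC)c(OC)cc1C(c1ccc(OC)c(OC)c1)=C2 | intermediate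
11 | 3,5-dimethoxybenzyl alcohol | COc1cc(CO)cc(OC)c1 | starting material
12 | 2-bromo-3,5-dimethoxybenzyl alcohol | COc1cc(CO)c(Br)c(OC)c1 | intermediate
13 | 2-bromo-3,5-dimethoxybenzyl chloride | COc1cc(CCl)c(Br)c(OC)c1 | intermediate
14 | (2-bromo-3,5-dimethoxybenzyl)magnesium chloride | COc1cc(C[Mg]Cl)c(Br)c(OC)c1 | intermediate
15 | rac-5-(2-bromo-3,5-dimethoxybenzyl)-10-(3,4-dimethoxyphenyl)-2,7,8-trimethoxy-5H-dibenzo[a,d][7]annulene-4,5-diol | COc1cc(CC2(O)c3cc(OC)c(OC)cc3C(c3ccc(OC)c(OC)c3)=Cc3cc(OC)cc(O)c32)c(Br)c(OC)c1 | intermediate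
16 | (5R)-5-(2-bromo-3,5-dimethoxybenzyl)-10-(3,4-dimethoxyphenyl)-2,7,8-trimethoxy-5H-dibenzo[a,d][7]annulen-4-ol | COc1cc(OC)c(Br)c(c1)C[C@@H]1c3cc(OC)c(OC)cc3C(c3ccc(OC)c(OC)c3)=Cc3cc(OC)cc(O)c31 | intermediate
17 | (5R)-5-(2-bromo-3,5-dimethoxybenzyl)-10-(3,4-dimethoxyphenyl)-2,7,8-trimethoxy-5H-dibenzo[a,d][7]annulen-4-yl trifluoromethanesulfonate | COc1cc(OC)c(Br)c(c1)C[C@@H]1c3cc(OC)c(OC)cc3C(c3ccc(OC)c(OC)c3)=Cc3cc(OC)cc(OS(=O)(=O)C(F)(F)F)c31 | intermediate
18 | (5R)-pentacyclic stilbene (10,11-didehydro hepta-O-methyl target; benzyl-ring C2 bonded to core C4) | COc1cc(OC)c2c(c1)C[C@@H]1c3cc(OC)c(OC)cc3C(c3ccc(OC)c(OC)c3)=Cc3cc(OC)cc-2c31 | intermediate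
19 | (5R,10S)-hepta-O-methyl ether of the target | COc1cc(OC)c2c(c1)C[C@@H]1c3cc(OC)c(OC)cc3[C@H](c3ccc(OC)c(OC)c3)Cc3cc(OC)cc-2c31 | intermediate
20 | CNP0306974.1, (5R,10S) in core numbering | Oc1cc(O)c2c(c1)C[C@@H]1c3cc(O)c(O)cc3[C@H](c3ccc(O)c(O)c3)Cc3cc(O)cc-2c31 | target

**Step count**

Total: 14 steps. Longest linear sequence: 11 steps (1–5, then 9–14); the three-step ring A branch (6–8) joins at step 9.

**Steps most likely to fail, with fallbacks**

Step 4 (DDQ dehydrogenation may be slow or unselective). The fallback builds the C10=C11 double bond in from the start; it sets out from 1 (with 6) and returns at 9. Veratrole 6 and 3,4-dimethoxybenzoic acid in P2O5–MeSO3H give bis(3,4-dimethoxyphenyl)methanone F1. The dienolate 3 (from 1 and LiN(iPr)2, THF, −78 °C) adds to this ketone in an aldol addition and the aldolate lactonises to 3,3-bis(3,4-dimethoxyphenyl)-6,8-dimethoxyisochroman-1-one F2. KOtBu in DMSO opens the lactone by β-elimination to 2-[2,2-bis(3,4-dimethoxyphenyl)ethenyl]-4,6-dimethoxybenzoic acid F3. (CF3CO)2O in CH2Cl2 at 0 °C (mixed anhydride, Friedel–Crafts acylation of the cis veratryl ring) closes this acid directly to 9.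

Step 10 (the enantioselectivity of the phosphoric acid reduction is untested on this ring system). The fallback is a classical resolution; it sets out from 15 and returns at 16. Diphenyl hydrogen phosphate (10 mol %) with the Hantzsch ester gives racemic 5-(2-bromo-3,5-dimethoxybenzyl)-10-(3,4-dimethoxyphenyl)-2,7,8-trimethoxy-5H-dibenzo[a,d][7]annulen-4-ol F4. (1S)-(−)-Camphanic chloride, Et3N and DMAP convert it into the (5R)-camphanate F5 and the (5S)-camphanate F6. These are separated by crystallisation or chromatography, and X-ray analysis of the bromine-containing ester fixes the configuration. LiOH in THF–H2O cleaves the (5R)-ester to 16.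

Step 12 (nickel-mediated closure of a hindered ArBr/ArOTf pair may give reduction instead of coupling). The fallback is a C–H arylation without the bromine; it sets out from 10 and returns at 18. (3,5-Dimethoxybenzyl)magnesium chloride F7, made from commercial 3,5-dimethoxybenzyl chloride and Mg, adds to 10 to give rac-5-(3,5-dimethoxybenzyl)-10-(3,4-dimethoxyphenyl)-2,7,8-trimethoxy-5H-dibenzo[a,d][7]annulene-4,5-diol F8. The conditions of step 10 give (5R)-5-(3,5-dimethoxybenzyl)-10-(3,4-dimethoxyphenyl)-2,7,8-trimethoxy-5H-dibenzo[a,d][7]annulen-4-ol F9. (CF3SO2)2O and pyridine give (5R)-5-(3,5-dimethoxybenzyl)-10-(3,4-dimethoxyphenyl)-2,7,8-trimethoxy-5H-dibenzo[a,d][7]annulen-4-yl trifluoromethanesulfonate F10. Pd(OAc)2, PCy3·HBF4, pivalic acid and K2CO3 in DMA at 110 °C then arylate either of the two equivalent ortho C–H positions of the benzyl ring and close the six-membered ring to 18. Competing arylation of ring B C6–H is the risk of this variant, which is why the brominated series is the main line.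

**Further compounds**

F1 | step 4 | bis(3,4-dimethoxyphenyl)methanone | COc1ccc(cc1OC)C(=O)c1ccc(OC)c(OC)c1
F2 | step 4 | 3,3-bis(3,4-dimethoxyphenyl)-6,8-dimethoxyisochroman-1-one | COc1cc2c(c(OC)c1)C(=O)OC(c1ccc(OC)c(OC)c1)(c1ccc(OC)c(OC)c1)C2
F3 | step 4 | 2-[2,2-bis(3,4-dimethoxyphenyl)ethenyl]-4,6-dimethoxybenzoic acid | COc1cc(C=C(c2ccc(OC)c(OC)c2)c2ccc(OC)c(OC)c2)c(C(=O)O)c(OC)c1
F4 | step 10 | rac-5-(2-bromo-3,5-dimethoxybenzyl)-10-(3,4-dimethoxyphenyl)-2,7,8-trimethoxy-5H-dibenzo[a,d][7]annulen-4-ol | COc1cc(OC)c(Br)c(c1)CC1c3cc(OC)c(OC)cc3C(c3ccc(OC)c(OC)c3)=Cc3cc(OC)cc(O)c31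
F5 | step 10 | (5R)-5-(2-bromo-3,5-dimethoxybenzyl)-10-(3,4-dimethoxyphenyl)-2,7,8-trimethoxy-5H-dibenzo[a,d][7]annulen-4-yl (1S,4R)-camphanate | COc1cc(OC)c(Br)c(c1)C[C@@H]1c3cc(OC)c(OC)cc3C(c3ccc(OC)c(OC)c3)=Cc3cc(OC)cc(OC(=O)[C@@]45CC[C@@](C)(C(=O)O4)C5(C)C)c31
F6 | step 10 | (5S)-5-(2-bromo-3,5-dimethoxybenzyl)-10-(3,4-dimethoxyphenyl)-2,7,8-trimethoxy-5H-dibenzo[a,d][7]annulen-4-yl (1S,4R)-camphanate | COc1cc(OC)c(Br)c(c1)C[C@H]1c3cc(OC)c(OC)cc3C(c3ccc(OC)c(OC)c3)=Cc3cc(OC)cc(OC(=O)[C@@]45CC[C@@](C)(C(=O)O4)C5(C)C)c31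
F7 | step 12 | (3,5-dimethoxybenzyl)magnesium chloride | COc1cc(C[Mg]Cl)cc(OC)c1
F8 | step 12 | rac-5-(3,5-dimethoxybenzyl)-10-(3,4-dimethoxyphenyl)-2,7,8-trimethoxy-5H-dibenzo[a,d][7]annulene-4,5-diol | COc1cc(CC2(O)c3cc(OC)c(OC)cc3C(c3ccc(OC)c(OC)c3)=Cc3cc(OC)cc(O)c32)cc(OC)c1
F9 | step 12 | (5R)-5-(3,5-dimethoxybenzyl)-10-(3,4-dimethoxyphenyl)-2,7,8-trimethoxy-5H-dibenzo[a,d][7]annulen-4-ol | COc1cc(OC)cc(c1)C[C@@H]1c3cc(OC)c(OC)cc3C(c3ccc(OC)c(OC)c3)=Cc3cc(OC)cc(O)c31
F10 | step 12 | (5R)-5-(3,5-dimethoxybenzyl)-10-(3,4-dimethoxyphenyl)-2,7,8-trimethoxy-5H-dibenzo[a,d][7]annulen-4-yl trifluoromethanesulfonate | COc1cc(OC)cc(c1)C[C@@H]1c3cc(OC)c(OC)cc3C(c3ccc(OC)c(OC)c3)=Cc3cc(OC)cc(OS(=O)(=O)C(F)(F)F)c31
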